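**Strategy.** The target is a cyclotetradecane (C1–C14) whose C1 and C4 are bridged trans (in,out) by an α-methylene-ε-lactone (O–C16–C15=C17). The array C16(=O)–C15(=CH2)–C1–C14–C13(O) is a Rauhut–Currier retron, so the lactone is disconnected at C1–C15: an acrylate on the C4 tertiary oxygen of a 14-membered 1(14)-en-13-one is closed across the ring. This one operation forms the C1–C15 bond, the seven-membered lactone, the exocyclic methylene and the C1 stereocentre, and leaves C13 as a ketone for reagent-controlled reduction. The precursor is a cyclotetradecatrienone carrying only the C4/C5 stereodiad, made from geranyl acetate by one Sharpless epoxidation and closed by enone-forming metathesis.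

Key step: step 13

Remark: cembrane numbering is used throughout (C1 = CH bearing C15; C4 = O-bearing quaternary carbon with methyl C18; C5 = CHOAc; C13 = CHOH; C16 = lactone C=O; C17 = exocyclic CH2); the SMILES is read as 1R,4R,5S,13R, 8E,11E.

**Step 1**
Reactants: 1 geranyl acetate
Product: 2 (2E,6E)-8-hydroxy-3,7-dimethylocta-2,6-dien-1-yl acetate
Conditions: SeO2 (cat.), t-BuOOH, salicylic acid (cat.), CH2Cl2, rt
Reagents that add atoms: tert-butyl hydroperoxide, CC(C)(C)OO
Why: SeO2 allylic oxidation (ene reaction, then [2,3]-shift) should hydroxylate the E-methyl of the remote, more electron-rich alkene (the alkene next to the acetate is deactivated), giving the future C3 as CH2OH without changing either alkene geometry.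

**Step 2**
Reactants: 2 (2E,6E)-8-hydroxy-3,7-dimethylocta-2,6-dien-1-yl acetate
Product: 3 (2E)-5-[(2R,3R)-3-(hydroxymethyl)-3-methyloxiran-2-yl]-3-methylpent-2-en-1-yl acetate
Conditions: Ti(OiPr)4 (10 mol%), D-(−)-DET (12 mol%), t-BuOOH, 4 Å MS, CH2Cl2, −20 °C
Reagents that add atoms: tert-butyl hydroperoxide, CC(C)(C)OO
Why: Sharpless asymmetric epoxidation acts only on the free 2-methylallylic alcohol, and with D-(−)-DET the E-2-methyl-2-en-1-ol should give the (2R,3R)-epoxy alcohol (L-(+)-DET gives the 2S,3S series), which fixes the C4–O bond as 4R and places the C5 oxygen for inversion in step 3.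

**Step 3**
Reactants: 3 (2E)-5-[(2R,3R)-3-(hydroxymethyl)-3-methyloxiran-2-yl]-3-methylpent-2-en-1-yl acetate
Product: 4 (2E,6S,7R)-1-acetoxy-7,8-dihydroxy-3,7-dimethyloct-2-en-6-yl benzoate
Conditions: Ti(OiPr)4 (1.5 equiv), PhCO2H (1.5 equiv), CH2Cl2, rt
Reagents that add atoms: benzoic acid, O=C(O)c1ccccc1
Why: In the titanium-mediated opening of a 2,3-epoxy alcohol the carboxylate attacks the carbon remote from the CH2OH (here secondary C5, C4 being quaternary) with SN2 inversion, which should give 5S while the C4–O bond (4R) is untouched.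

**Step 4**
Reactants: 4 (2E,6S,7R)-1-acetoxy-7,8-dihydroxy-3,7-dimethyloct-2-en-6-yl benzoate
Product: 5 (2E,6S,7R)-1-acetoxy-7-hydroxy-3,7-dimethyl-8-(tosyloxy)oct-2-en-6-yl benzoate
Conditions: TsCl, Et3N, DMAP (cat.), CH2Cl2, 0 °C
Reagents that add atoms: p-toluenesulfonyl chloride, Cc1ccc(S(=O)(=O)Cl)cc1
Why: Sulfonylation should take place only at the primary hydroxyl, the tertiary one being too hindered, which turns C3 into the electrophile.

**Step 5**
Reactants: 5 (2E,6S,7R)-1-acetoxy-7-hydroxy-3,7-dimethyl-8-(tosyloxy)oct-2-en-6-yl benzoate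
Product: 7 (2E,6S,7R)-3,7-dimethylundeca-2,10-diene-1,6,7-triol, via (2E,6S)-1-acetoxy-3-methyl-6-[(2R)-2-methyloxiran-2-yl]hex-2-en-6-yl benzoate 6 (not isolated)
Conditions: allylMgBr (8 equiv), CuI (10 mol%), THF, −40 → 0 °C; aq. NH4Cl
Reagents that add atoms: allylmagnesium bromide, C=CC[Mg]Br
Why: The magnesium alkoxide of the tertiary alcohol should displace the neighbouring tosylate (3-exo-tet) to the 2,2-disubstituted oxirane 6, which the allylcopper species opens at its CH2 carbon (copper-catalysed Grignard epoxide opening) to form C2–C3 without touching C4, while excess reagent cleaves the benzoate and the acetate.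

**Step 6**
Reactants: 7 (2E,6S,7R)-3,7-dimethylundeca-2,10-diene-1,6,7-triol
Product: 8 (2E,6S,7R)-7-hydroxy-3,7-dimethylundeca-2,10-diene-1,6-diyl diacetate
Conditions: Ac2O (2.2 equiv), pyridine, DMAP (cat.), CH2Cl2, 0 °C
Reagents that add atoms: acetic anhydride, CC(=O)OC(C)=O
Why: Acylation should esterify the primary allylic and the secondary C5 hydroxyls but not the hindered tertiary C4–OH, giving the C5 acetate of the target and the allylic acetate needed in step 9.

**Step 7**
Reactants: 9 pent-1-en-4-yn-3-ol (racemic)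
Product: 11 (1E)-1-iodo-2-methylpenta-1,4-dien-3-ol, via [(1E)-3-(dimethylalumanyloxy)-2-methylpenta-1,4-dien-1-yl]dimethylalumane 10 (not isolated)
Conditions: AlMe3 (3 equiv), Cp2ZrCl2 (0.3 equiv), CH2Cl2, 0 °C → rt; then I2, THF, −30 °C
Reagents that add atoms: trimethylaluminium, C[Al](C)C; iodine, II
Why: Negishi zirconium-catalysed carboalumination adds methyl and aluminium syn across the alkyne with aluminium at the terminal carbon, and iodinolysis with retention should give the E-iodide; the carbinol centre (C13) is left racemic because it is oxidised in step 10.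

**Step 8**
Reactants: 11 (1E)-1-iodo-2-methylpenta-1,4-dien-3-ol
Product: 12 (1E)-2-methyl-1-(4,4,5,5-tetramethyl-1,3,2-dioxaborolan-2-yl)penta-1,4-dien-3-ol
Conditions: B2pin2, PdCl2(dppf) (3 mol%), KOPh, toluene, 50 °C
Reagents that add atoms: bis(pinacolato)diboron, CC1(C)OB(OC1(C)C)B1OC(C)(C)C(C)(C)O1
Why: Miyaura borylation of the alkenyl iodide proceeds with retention of the E geometry and tolerates the free alcohol.

**Step 9**
Reactants: 8 (2E,6S,7R)-7-hydroxy-3,7-dimethylundeca-2,10-diene-1,6-diyl diacetate; 12 (1E)-2-methyl-1-(4,4,5,5-tetramethyl-1,3,2-dioxaborolan-2-yl)penta-1,4-dien-3-ol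
Product: 13 (4E,7E,11S,12R)-3,12-dihydroxy-4,8,12-trimethylhexadeca-1,4,7,15-tetraen-11-yl acetate (C3 epimers)
Conditions: Pd(PPh3)4 (5 mol%), CsF, THF, 60 °C
Reagents that add atoms: none
Why: In this allyl–alkenyl Suzuki–Miyaura coupling Pd(0) ionises only the primary allylic acetate, and transmetalation from the fluoride-activated alkenylboronate followed by reductive elimination at the less hindered π-allyl terminus should form C10–C11 and the skipped 8E,11E-diene with retention of both geometries.

**Step 10**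
Reactants: 13 (4E,7E,11S,12R)-3,12-dihydroxy-4,8,12-trimethylhexadeca-1,4,7,15-tetraen-11-yl acetate
Product: 14 (4E,7E,11S,12R)-12-hydroxy-4,8,12-trimethyl-3-oxohexadeca-1,4,7,15-tetraen-11-yl acetate
Conditions: Dess–Martin periodinane, pyridine, CH2Cl2, 0 °C
Reagents that add atoms: none
Why: Dess–Martin oxidation should convert the secondary bis-allylic alcohol into the divinyl ketone (erasing the unset C13 centre) while the tertiary alcohol cannot be oxidised.

**Step 11**
Reactants: 14 (4E,7E,11S,12R)-12-hydroxy-4,8,12-trimethyl-3-oxohexadeca-1,4,7,15-tetraen-11-yl acetate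
Product: 15 (1S,2R,5E,8E,11E)-2-hydroxy-2,8,12-trimethyl-7-oxocyclotetradeca-5,8,11-trien-1-yl acetate
Conditions: Grubbs II (10 mol%), 1,4-benzoquinone (20 mol%), CH2Cl2 (1 mM), 40 °C
Reagents that add atoms: none
Why: Ring-closing metathesis between the terminal alkene (type I) and the vinyl ketone (type II) under high dilution should close the 14-membered ring as the conjugated E-enone (C1=C14), the trisubstituted alkenes being inert to the catalyst.

**Step 12**
Reactants: 15 (1S,2R,5E,8E,11E)-2-hydroxy-2,8,12-trimethyl-7-oxocyclotetradeca-5,8,11-trien-1-yl acetate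
Product: 16 (1S,2R,5E,8E,11E)-1-acetoxy-2,8,12-trimethyl-7-oxocyclotetradeca-5,8,11-trien-2-yl prop-2-enoate
Conditions: acryloyl chloride, i-Pr2NEt, DMAP (cat.), CH2Cl2, 0 °C → rt
Reagents that add atoms: acryloyl chloride, C=CC(=O)Cl
Why: DMAP-catalysed acylation of the tertiary alcohol installs C15–C17; it is placed after the metathesis because an acrylate present earlier would close a seven-membered unsaturated lactone with the butenyl chain.

**Step 13**
Reactants: 16 (1S,2R,5E,8E,11E)-1-acetoxy-2,8,12-trimethyl-7-oxocyclotetradeca-5,8,11-trien-2-yl prop-2-enoate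
Product: 17 (1R,4R,5S,8E,11E)-5-acetoxy-13-oxocembra-8,11,15(17)-trien-16,4-olide
Conditions: PMe3 (0.5 equiv), t-AmOH (2 mM), rt
Reagents that add atoms: none
Why: This is an intramolecular Rauhut–Currier reaction: PMe3 adds reversibly to the unsubstituted β-carbon (C17) of the acrylate, the resulting ester enolate (C15) adds 1,4 to C1 of the ring enone, and proton transfer followed by E1cB loss of PMe3 restores the C15=C17 methylene. The closest known reactions are phosphine-catalysed Rauhut–Currier cycloisomerisations of enoate–enone pairs, including transannular cases and O-tethered acrylates that give α-methylene lactones; only the ring size is new here. The oxepanone ring closes in the 7-exo-trig mode (C14 stays outside the new ring), which completes the in,out-bridged bicycle. C1 is set by C4: in the chair-like seven-membered transition state the two macrocycle bonds (C4–C5 and C1–C14) should take the pseudo-equatorial positions with C18 axial, and this diequatorial arrangement is the trans 1R,4R relationship of the target. The step needs chemoselectivity (phosphine on the acrylate, not on the β-substituted enones, secured by the unsubstituted acrylate terminus) and regioselectivity (C1, not C11, secured because attack at C11 would need an eleven-membered ring), and the weakly basic phosphine in tert-amyl alcohol is chosen so that the enolates are protonated before they can move the skipped C8–C12 diene into conjugation.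

**Step 14**
Reactants: 17 (1R,4R,5S,8E,11E)-5-acetoxy-13-oxocembra-8,11,15(17)-trien-16,4-olide
Product: 18 target
Conditions: (S)-Me-CBS (0.5 equiv), catecholborane, toluene, −78 °C
Reagents that add atoms: none
Why: Corey–Bakshi–Shibata reduction with the (S)-oxazaborolidine treats the α-methylalkenyl group as the large substituent and should deliver hydride to give the 13R allylic alcohol under reagent control, while the α-methylene lactone and the acetate do not react with catecholborane at −78 °C.

**Compound list**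
1 | geranyl acetate [(2E)-3,7-dimethylocta-2,6-dien-1-yl acetate] | CC(=O)OC/C=C(\C)CCC=C(C)C | starting material
2 | (2E,6E)-8-hydroxy-3,7-dimethylocta-2,6-dien-1-yl acetate | CC(=O)OC/C=C(\C)CC/C=C(\C)CO | intermediate
3 | (2E)-5-[(2R,3R)-3-(hydroxymethyl)-3-methyloxiran-2-yl]-3-methylpent-2-en-1-yl acetate | CC(=O)OC/C=C(\C)CC[C@H]1O[C@]1(C)CO | intermediate
4 | (2E,6S,7R)-1-acetoxy-7,8-dihydroxy-3,7-dimethyloct-2-en-6-yl benzoate | CC(=O)OC/C=C(\C)CC[C@H](OC(=O)c1ccccc1)[C@](C)(O)CO | intermediate
5 | (2E,6S,7R)-1-acetoxy-7-hydroxy-3,7-dimethyl-8-(tosyloxy)oct-2-en-6-yl benzoate | CC(=O)OC/C=C(\C)CC[C@H](OC(=O)c1ccccc1)[C@](C)(O)COS(=O)(=O)c1ccc(C)cc1 | intermediate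
6 | (2E,6S)-1-acetoxy-3-methyl-6-[(2R)-2-methyloxiran-2-yl]hex-2-en-6-yl benzoate | CC(=O)OC/C=C(\C)CC[C@H](OC(=O)c1ccccc1)[C@@]1(C)CO1 | intermediate (not isolated)
7 | (2E,6S,7R)-3,7-dimethylundeca-2,10-diene-1,6,7-triol | OC/C=C(\C)CC[C@H](O)[C@](C)(O)CCC=C | intermediate
8 | (2E,6S,7R)-7-hydroxy-3,7-dimethylundeca-2,10-diene-1,6-diyl diacetate | CC(=O)OC/C=C(\C)CC[C@H](OC(C)=O)[C@](C)(O)CCC=C | intermediate
9 | pent-1-en-4-yn-3-ol (racemic) | C=CC(O)C#C | starting material
10 | [(1E)-3-(dimethylalumanyloxy)-2-methylpenta-1,4-dien-1-yl]dimethylalumane | C=CC(O[Al](C)C)/C(C)=C/[Al](C)C | intermediate (not isolated)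
11 | (1E)-1-iodo-2-methylpenta-1,4-dien-3-ol | C=CC(O)/C(C)=C/I | intermediate
12 | (1E)-2-methyl-1-(4,4,5,5-tetramethyl-1,3,2-dioxaborolan-2-yl)penta-1,4-dien-3-ol | C=CC(O)/C(C)=C/B1OC(C)(C)C(C)(C)O1 | intermediate
13 | (4E,7E,11S,12R)-3,12-dihydroxy-4,8,12-trimethylhexadeca-1,4,7,15-tetraen-11-yl acetate | C=CC(O)/C(C)=C/C/C=C(\C)CC[C@H](OC(C)=O)[C@](C)(O)CCC=C | intermediate
14 | (4E,7E,11S,12R)-12-hydroxy-4,8,12-trimethyl-3-oxohexadeca-1,4,7,15-tetraen-11-yl acetate | C=CC(=O)/C(C)=C/C/C=C(\C)CC[C@H](OC(C)=O)[C@](C)(O)CCC=C | intermediate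
15 | (1S,2R,5E,8E,11E)-2-hydroxy-2,8,12-trimethyl-7-oxocyclotetradeca-5,8,11-trien-1-yl acetate | O[C@]1(C)CC/C=C/C(=O)/C(C)=C/C/C=C(\C)CC[C@@H]1OC(C)=O | intermediate
16 | (1S,2R,5E,8E,11E)-1-acetoxy-2,8,12-trimethyl-7-oxocyclotetradeca-5,8,11-trien-2-yl prop-2-enoate | C=CC(=O)O[C@]1(C)CC/C=C/C(=O)/C(C)=C/C/C=C(\C)CC[C@@H]1OC(C)=O | intermediate
17 | (1R,4R,5S,8E,11E)-5-acetoxy-13-oxocembra-8,11,15(17)-trien-16,4-olide | C=C1C(=O)O[C@]2(C)CC[C@@H]1CC(=O)/C(C)=C/C/C=C(\C)CC[C@@H]2OC(C)=O | intermediate
18 | target | C=C1C(=O)O[C@]2(C)CC[C@@H]1C[C@@H](O)/C(C)=C/C/C=C(\C)CC[C@@H]2OC(C)=O | target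

**Step count.** Total: 14 steps. Longest linear sequence: 12 steps (steps 1–6, then 9–14).

**Steps most likely to fail**

Step 13. The seven-membered closure may be slow, so that the phosphonium enolate oligomerises or shifts the skipped diene into conjugation, or the facial selectivity at C1 may be poor. The fallback sets out from 15 and uses a stepwise Michael/olefination sequence. Esterification of the tertiary alcohol with 2-(diethoxyphosphoryl)acetic acid (DIC, DMAP) should give (1S,2R,5E,8E,11E)-1-acetoxy-2,8,12-trimethyl-7-oxocyclotetradeca-5,8,11-trien-2-yl 2-(diethoxyphosphoryl)acetate F1. Cs2CO3 in MeCN should then bring about the intramolecular Michael addition of the phosphonoacetate anion to C1 (reversible, so the diequatorial trans lactone can be reached by equilibration) to give (1R,4R,5S,8E,11E)-5-acetoxy-15-(diethoxyphosphoryl)-13-oxo-17-norcembra-8,11-dien-16,4-olide F2. Horner–Wadsworth–Emmons methylenation with aqueous formaldehyde and K2CO3 comes back to the route at 17.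

Step 11. Cross-metathesis oligomerisation, ruthenium hydride migration of the skipped diene, or decomposition of the divinyl ketone may defeat the macrocyclisation. The fallback sets out from 8 and 12 and closes the ring at C10–C11 instead. Oxidation of 12 (MnO2) should give (1E)-2-methyl-1-(4,4,5,5-tetramethyl-1,3,2-dioxaborolan-2-yl)penta-1,4-dien-3-one F3. Intermolecular cross-metathesis of 8 with F3 (Hoveyda–Grubbs II) should form the C1=C14 E-enone in (2E,6S,7R,10E,13E)-7-hydroxy-3,7,13-trimethyl-12-oxo-14-(4,4,5,5-tetramethyl-1,3,2-dioxaborolan-2-yl)tetradeca-2,10,13-triene-1,6-diyl diacetate F4. An intramolecular Pd-catalysed allyl–alkenyl Suzuki coupling (Pd(PPh3)4, CsF, THF, 2 mM) comes back to the route at 15.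

Step 5. Ester cleavage beside the oxirane may be faster than its opening, leading to acyl transfer, epoxide migration or attack at the wrong carbon. The fallback sets out from 5 and forms C2–C3 by a radical reaction that generates no alkoxide. DBU should give the oxirane 6, now isolated. MgI2 (Et2O, −20 °C) should open it at CH2 to (2E,6S,7S)-1-acetoxy-7-hydroxy-8-iodo-3,7-dimethyloct-2-en-6-yl benzoate F5. Keck radical allylation (allyltributylstannane, AIBN, benzene, 80 °C) should give (2E,6S,7R)-1-acetoxy-7-hydroxy-3,7-dimethylundeca-2,10-dien-6-yl benzoate F6. Methanolysis of both esters (K2CO3, MeOH) comes back to the route at 7.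

**Further compounds**
F1 | step 13 | (1S,2R,5E,8E,11E)-1-acetoxy-2,8,12-trimethyl-7-oxocyclotetradeca-5,8,11-trien-2-yl 2-(diethoxyphosphoryl)acetate | CCOP(=O)(OCC)CC(=O)O[C@]1(C)CC/C=C/C(=O)/C(C)=C/C/C=C(\C)CC[C@@H]1OC(C)=O
F2 | step 13 | (1R,4R,5S,8E,11E)-5-acetoxy-15-(diethoxyphosphoryl)-13-oxo-17-norcembra-8,11-dien-16,4-olide (C15 epimers) | CCOP(=O)(OCC)C1C(=O)O[C@]2(C)CC[C@@H]1CC(=O)/C(C)=C/C/C=C(\C)CC[C@@H]2OC(C)=O
F3 | step 11 | (1E)-2-methyl-1-(4,4,5,5-tetramethyl-1,3,2-dioxaborolan-2-yl)penta-1,4-dien-3-one | C=CC(=O)/C(C)=C/B1OC(C)(C)C(C)(C)O1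
F4 | step 11 | (2E,6S,7R,10E,13E)-7-hydroxy-3,7,13-trimethyl-12-oxo-14-(4,4,5,5-tetramethyl-1,3,2-dioxaborolan-2-yl)tetradeca-2,10,13-triene-1,6-diyl diacetate | CC(=O)OC/C=C(\C)CC[C@H](OC(C)=O)[C@](C)(O)CC/C=C/C(=O)/C(C)=C/B1OC(C)(C)C(C)(C)O1
F5 | step 5 | (2E,6S,7S)-1-acetoxy-7-hydroxy-8-iodo-3,7-dimethyloct-2-en-6-yl benzoate | CC(=O)OC/C=C(\C)CC[C@H](OC(=O)c1ccccc1)[C@](C)(O)CI
F6 | step 5 | (2E,6S,7R)-1-acetoxy-7-hydroxy-3,7-dimethylundeca-2,10-dien-6-yl benzoate | CC(=O)OC/C=C(\C)CC[C@H](OC(=O)c1ccccc1)[C@](C)(O)CCC=C
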